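**Retrosynthetic overview**

1. The three ring oxygens come from one enone (C7=O, C8=C9): C8-acylation ⇐ osmylation of C8=C9 anti to the C7 angelate ⇐ catalyst-controlled reduction of the C7 ketone.
2. The C7 enone comes from a C7=C8 cycloheptene by singlet-oxygen ene reaction; the cyclohexenone (C1–C4, C10, C11) comes from an enantioselective aldol condensation of a meso cis-1,3-diacetylcyclobutane.
3. Key disconnection: C7–C8 and C9–C10. A two-carbon vinylphosphonium unit is inserted between C10 (exocyclic methylene → tertiary radical by hydrogen-atom transfer) and the C7 aldehyde (Giese addition, reduction to the ylide, intramolecular Wittig).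
4. Enabling feature: C10 is a methyl-bearing quaternary carbon of the four-membered ring (C4–C5–C11–C10), so it can be unmasked from C=CH2 plus H•. It lies 1,3-cis across that ring from C5, whose gem-dimethyl carbon C6 carries C7 as a non-enolisable aldehyde, so a two-carbon bridge spans the two termini.
5. Ring order: cyclobutane (dichloroketene [2+2], step 2) → seven-membered ring (step 9) → cyclohexenone (step 10).

Key step: step 9

Remark: ring positions use longipinane numbering (C1 ketone, C2=C3 with methyl on C3, C4 and C11 cyclobutane bridgeheads, C5, C6 gem-dimethyl, C7–C9, C10 quaternary); α is the face of the seven-membered ring on the C11 side, β the face on the C4 side.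

Remark: 1, 15, 26 and 30 are taken as commercial; 8–10, 12 and 13 are carried as mixtures at the carbinol carbons (left open in the SMILES), which step 8 erases; SMILES of racemic or meso compounds show relative configuration.

**Step 1**
Reactants: 1 2,2-dimethylbut-3-en-1-ol
Product: 2 tert-butyl[(2,2-dimethylbut-3-en-1-yl)oxy]diphenylsilane
Conditions: TBDPSCl, imidazole, DMF, 0 °C to rt
Reagents that add atoms: tert-butyl(chloro)diphenylsilane, CC(C)(C)[Si](Cl)(c1ccccc1)c1ccccc1
Why: imidazole-promoted silylation of a primary alcohol; the bulky silyl ether should survive zinc salts, acetic acid, amide bases and the methylenation, and no stereocentre is involved.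

**Step 2**
Reactants: 2 tert-butyl[(2,2-dimethylbut-3-en-1-yl)oxy]diphenylsilane; 3 trichloroacetyl chloride
Product: 5 2,2-dichloro-3-[1-(tert-butyldiphenylsilyloxy)-2-methylpropan-2-yl]cyclobutan-1-one (racemic), via dichloroketene 4 (not isolated)
Conditions: Zn(Cu), POCl3, Et2O, reflux, slow addition of 3
Reagents that add atoms: none
Why: thermal [2+2] cycloaddition of dichloroketene generated in situ with the terminal alkene should give the 3-substituted 2,2-dichlorocyclobutanone (carbonyl carbon to the CH2 terminus); its one stereocentre disappears in step 3.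

**Step 3**
Reactants: 5 the dichlorocyclobutanone
Product: 6 3-[1-(tert-butyldiphenylsilyloxy)-2-methylpropan-2-yl]cyclobutan-1-one
Conditions: Zn dust, AcOH, rt
Reagents that add atoms: none
Why: zinc-mediated reductive dechlorination of an α,α-dichloroketone; the product is achiral.

**Step 4**
Reactants: 6 the cyclobutanone; 7 acetaldehyde (two equivalents)
Product: 9 2,4-bis(1-hydroxyethyl)-3-[1-(tert-butyldiphenylsilyloxy)-2-methylpropan-2-yl]cyclobutan-1-one (hydroxyethyl arms cis to each other and trans to the C3 substituent), via mono-aldol 8 (not isolated)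
Conditions: LDA, THF, −78 °C; 7; then LDA, −78 °C; 7; aq NH4Cl, −78 °C
Reagents that add atoms: none
Why: two successive kinetic lithium-enolate aldol additions; each new ring stereocentre should form anti to the bulky C3 substituent, which places the two arms cis to each other and trans to it, while the carbinol centres are uncontrolled and are erased in step 8.

**Step 5**
Reactants: 9 the bis-aldol
Product: 10 2,4-bis[1-(triethylsilyloxy)ethyl]-3-[1-(tert-butyldiphenylsilyloxy)-2-methylpropan-2-yl]cyclobutan-1-one
Conditions: TESOTf, 2,6-lutidine, CH2Cl2, −78 °C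
Reagents that add atoms: triethylsilyl trifluoromethanesulfonate, CC[Si](CC)(CC)OS(=O)(=O)C(F)(F)F
Why: silyl triflate silylation of the secondary alcohols, which blocks retro-aldol cleavage and β-elimination of the β-hydroxy cyclobutanone in the next step.

**Step 6**
Reactants: 10 the bis-silyl ether ketone; 11 dibromomethane
Product: 12 the corresponding 1-methylidenecyclobutane (ring configuration unchanged)
Conditions: Zn, TiCl4, THF/CH2Cl2, 0 °C to rt
Reagents that add atoms: none
Why: Takai–Lombardo methylenation, a non-basic zinc–titanium carbenoid olefination that should convert the hindered, epimerisable ketone into the exocyclic alkene without touching the α-stereocentres.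

**Step 7**
Reactants: 12 the tris-silyl ether
Product: 13 2-[2,4-bis(1-hydroxyethyl)-3-methylidenecyclobutyl]-2-methylpropan-1-ol
Conditions: TBAF, THF, rt
Reagents that add atoms: none
Why: fluoride-induced cleavage of all three silyl ethers.

**Step 8**
Reactants: 13 the triol
Product: 14 2-(2,4-diacetyl-3-methylidenecyclobutyl)-2-methylpropanal (acetyl groups cis to each other and trans to the aldehyde chain; meso)
Conditions: Dess–Martin periodinane, NaHCO3, CH2Cl2, 0 °C, used at once
Reagents that add atoms: none
Why: Dess–Martin oxidation is neutral and non-enolising, so it should give the meso diketo aldehyde without moving the exocyclic double bond into conjugation; the carbinol mixtures converge to one compound.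

**Step 9**
Reactants: 14 the meso diketo aldehyde; 15 vinyltriphenylphosphonium bromide
Product: 19 1,1'-(1,5,5-trimethylbicyclo[4.1.1]oct-3-ene-7,8-diyl)di(ethan-1-one) (both acetyl groups anti to the four-carbon bridge; meso), via tertiary radical 16 (not isolated), via phosphonium ylide 17 (not isolated), via oxaphosphetane 18 (not isolated)
Conditions: 15 (3 equiv), Fe(acac)3 (10 mol %), PhSiH3, i-PrOH (2 equiv), THF/CH2Cl2, 30 °C, slow addition of 14
Reagents that add atoms: none
Why: Proposed new method: a ferric hydride formed from Fe(acac)3 and the silane should transfer a hydrogen atom to the exocyclic CH2 of 14, creating the C10 methyl group and the tertiary cyclobutyl radical 16; this nucleophilic radical adds to the β-carbon of the cationic acceptor 15 (Giese addition, C9–C10), the α-phosphonio radical is reduced by the ferrous complex to ylide 17 (radical–polar crossover), and the ylide closes onto the C7 aldehyde through oxaphosphetane 18 (intramolecular Wittig, C7=C8). The closest known reaction types are HAT-initiated Giese/aldol annulations of alkenyl aldehydes with enones, photoredox addition of alkyl radicals to vinylphosphonium salts followed by Wittig olefination, and the classical nucleophile/vinylphosphonium annulation; new here is the pairing of metal-hydride HAT with a phosphonium acceptor and a seven-membered ring. The seven-membered ring is closed in a (5+2) sense by the intramolecular Wittig reaction, which can only give the cis ring alkene, so no stereocentre arises at C7 or C8. The one new stereocentre, quaternary C10, is set in the Giese step: the acceptor must approach from the ring face opposite to the two flanking cis acetyl groups on C4 and C11, which is the face of the C5 side chain, and only that adduct can reach the aldehyde. The step needs (a) HAT to a single alkene (14 has only one), (b) trapping of 16 faster than its 1,5-hydrogen abstraction from the aldehyde (excess of the very electrophilic 15, slow addition of 14), (c) an ylide that is not quenched (weakly acidic alcohol only, low loading of the acac complex), and (d) Wittig reaction at the aldehyde rather than at an acetyl group, which the substrate secures because the acetyl groups are trans to the new chain on adjacent ring carbons (closure there would need a trans-fused bicyclo[3.2.0]heptene) while the aldehyde is 1,3-cis.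

**Step 10**
Reactants: 19 the meso bicyclic diketone
Product: 20 longipina-2,7-dien-1-one
Conditions: 9-amino-9-deoxy-epi-quinidine or 9-amino-9-deoxy-epi-quinine (20 mol %, the one that leads to 20), AcOH (60 mol %), 4 Å MS, toluene, 0 °C to rt
Reagents that add atoms: none
Why: enamine-catalysed desymmetrising intramolecular aldol condensation (the type known for 4-substituted heptane-2,6-diones), in which the chiral primary amine should select one of the two enantiotopic, 1,3-diaxially held acetyl groups as donor and so fix the absolute configuration of C4, C5, C10 and C11 in one step; the pseudo-enantiomer that makes the C11 acetyl the donor is identified by a test reaction.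

**Step 11**
Reactants: 20 longipina-2,7-dien-1-one
Product: 22 longipina-2,8-diene-1,7-dione, via allylic hydroperoxide 21 (not isolated)
Conditions: O2, tetraphenylporphyrin (cat.), visible light (>500 nm), CH2Cl2, 0 °C; then Ac2O, pyridine, DMAP (cat.), 0 °C to rt
Reagents that add atoms: dioxygen, O=O
Why: Schenck ene reaction followed by Kornblum–DeLaMare dehydration; the only allylic hydrogens are on C9 (C6 is quaternary), so oxygen should enter at C7 with shift of the double bond to C8=C9, the C7 epimers of 21 converge to the enone, and the electron-poor C2=C3 bond is inert.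

**Step 12**
Reactants: 22 the dienedione
Product: 23 1-(triethylsilyloxy)-3-methylidenelongipina-1,8-dien-7-one (C1 silyl dienol ether of 22)
Conditions: TESOTf, Et3N, CH2Cl2, −78 to 0 °C
Reagents that add atoms: triethylsilyl trifluoromethanesulfonate, CC[Si](CC)(CC)OS(=O)(=O)C(F)(F)F
Why: soft enolisation; only the C1 enone has an acidic γ-methyl group, whereas the C7 enone is flanked by the quaternary carbons C6 and C10 and cannot enolise, so the C1 carbonyl alone should be masked.

**Step 13**
Reactants: 23 the silyl dienol ether
Product: 25 7β-hydroxylongipina-2,8-dien-1-one, via hydroxy dienol ether 24 (not isolated)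
Conditions: (S)-2-methyl-CBS-oxazaborolidine (0.5 equiv), catecholborane, toluene, −78 °C; MeOH; then 1 M HCl, THF, 0 °C
Reagents that add atoms: none
Why: Corey–Bakshi–Shibata reduction of the only free ketone; because the lower face of the tricycle is almost mirror-symmetric (C1=O and C3–CH3, which break the symmetry, lie on the far side), C7 cannot be set by the substrate and is set by the catalyst, the (S)-catalyst being chosen on the usual model with quaternary C6 as the large group, and the acidic work-up should return the conjugated C1 enone.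

**Step 14**
Reactants: 25 7β-hydroxylongipina-2,8-dien-1-one; 26 angelic acid
Product: 28 7β-angeloyloxylongipina-2,8-dien-1-one, via mixed anhydride 27 (not isolated)
Conditions: 26, 2,4,6-trichlorobenzoyl chloride, Et3N, toluene, rt; then 25, toluene, 80 °C, no DMAP
Reagents that add atoms: none
Why: Yamaguchi esterification through the mixed anhydride without DMAP, conditions chosen because they should not isomerise the (Z)-angelate to the tiglate; C7–OH is the only hydroxyl group.

**Step 15**
Reactants: 28 the angelate
Product: 29 7β-angeloyloxy-8α,9α-dihydroxylongipin-2-en-1-one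
Conditions: OsO4 (5 mol %), NMO, acetone/H2O, rt
Reagents that add atoms: N-methylmorpholine N-oxide, C[N+]1([O-])CCOCC1, and water, O (both delivered through osmium tetroxide, O=[Os](=O)(=O)=O)
Why: osmium-catalysed syn-dihydroxylation (Upjohn conditions); the cis C8=C9 bond should react in preference to the two conjugated trisubstituted alkenes, and attack anti to the allylic C7 acyloxy group places both new hydroxyl groups on the α face, cis to each other and trans to O7.

**Step 16**
Reactants: 29 the diol; 30 (R)-2-methylbutanoic acid
Product: 31 7β-angeloyloxy-8α-[(R)-2-methylbutanoyloxy]-9α-hydroxylongipin-2-en-1-one (CNP0206166.1)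
Conditions: EDC·HCl, DMAP (10 mol %), CH2Cl2, −20 to 0 °C
Reagents that add atoms: none
Why: carbodiimide/DMAP (Steglich) esterification; the C8 hydroxyl, flanked by two CH carbons, should be acylated in preference to the C9 hydroxyl, which is neopentylic to quaternary C10, and low temperature with catalytic DMAP limits acyl migration and epimerisation of the acid's α-stereocentre.

**Compound list**

1 | 2,2-dimethylbut-3-en-1-ol | C=CC(C)(C)CO | starting material
2 | tert-butyl[(2,2-dimethylbut-3-en-1-yl)oxy]diphenylsilane | C=CC(C)(C)CO[Si](c1ccccc1)(c1ccccc1)C(C)(C)C | intermediate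
3 | trichloroacetyl chloride | ClC(=O)C(Cl)(Cl)Cl | starting material
4 | dichloroketene | O=C=C(Cl)Cl | intermediate
5 | 2,2-dichloro-3-[1-(tert-butyldiphenylsilyloxy)-2-methylpropan-2-yl]cyclobutan-1-one (racemic) | O=C1CC(C(C)(C)CO[Si](c2ccccc2)(c2ccccc2)C(C)(C)C)C1(Cl)Cl | intermediate
6 | 3-[1-(tert-butyldiphenylsilyloxy)-2-methylpropan-2-yl]cyclobutan-1-one | O=C1CC(C(C)(C)CO[Si](c2ccccc2)(c2ccccc2)C(C)(C)C)C1 | intermediate
7 | acetaldehyde | CC=O | starting material
8 | trans-2-(1-hydroxyethyl)-3-[1-(tert-butyldiphenylsilyloxy)-2-methylpropan-2-yl]cyclobutan-1-one (racemic, carbinol epimers) | O=C1C[C@@H](C(C)(C)CO[Si](c2ccccc2)(c2ccccc2)C(C)(C)C)[C@@H]1C(C)O | intermediate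
9 | 2,4-bis(1-hydroxyethyl)-3-[1-(tert-butyldiphenylsilyloxy)-2-methylpropan-2-yl]cyclobutan-1-one (arms cis, both trans to the C3 group) | O=C1[C@H](C(C)O)[C@@H](C(C)(C)CO[Si](c2ccccc2)(c2ccccc2)C(C)(C)C)[C@@H]1C(C)O | intermediate
10 | bis(triethylsilyl) ether of 9 | O=C1[C@H](C(C)O[Si](CC)(CC)CC)[C@@H](C(C)(C)CO[Si](c2ccccc2)(c2ccccc2)C(C)(C)C)[C@@H]1C(C)O[Si](CC)(CC)CC | intermediate
11 | dibromomethane | BrCBr | starting material
12 | 1-methylidene analogue of 10 | C=C1[C@H](C(C)O[Si](CC)(CC)CC)[C@@H](C(C)(C)CO[Si](c2ccccc2)(c2ccccc2)C(C)(C)C)[C@@H]1C(C)O[Si](CC)(CC)CC | intermediate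
13 | 2-[2,4-bis(1-hydroxyethyl)-3-methylidenecyclobutyl]-2-methylpropan-1-ol | C=C1[C@H](C(C)O)[C@@H](C(C)(C)CO)[C@@H]1C(C)O | intermediate
14 | 2-(2,4-diacetyl-3-methylidenecyclobutyl)-2-methylpropanal (acetyls cis, trans to the chain; meso) | C=C1[C@H](C(C)=O)[C@@H](C(C)(C)C=O)[C@@H]1C(C)=O | intermediate
15 | vinyltriphenylphosphonium bromide | C=C[P+](c1ccccc1)(c1ccccc1)c1ccccc1.[Br-] | starting material
16 | tertiary 1-methylcyclobutyl radical from 14 | C[C]1[C@H](C(C)=O)[C@@H](C(C)(C)C=O)[C@@H]1C(C)=O | intermediate
17 | triphenylphosphonium ylide (new two-carbon chain on C10, cis to the aldehyde chain) | C[C@]1(CC=P(c2ccccc2)(c2ccccc2)c2ccccc2)[C@H](C(C)=O)[C@@H](C(C)(C)C=O)[C@@H]1C(C)=O | intermediate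
18 | ring-fused oxaphosphetane | CC1(C)C2OP(c3ccccc3)(c3ccccc3)(c3ccccc3)C2C[C@@]2(C)[C@H](C(C)=O)[C@@H]1[C@@H]2C(C)=O | intermediate
19 | 1,1'-(1,5,5-trimethylbicyclo[4.1.1]oct-3-ene-7,8-diyl)di(ethan-1-one) (meso) | CC1(C)C=CC[C@@]2(C)[C@H](C(C)=O)[C@@H]1[C@@H]2C(C)=O | intermediate
20 | longipina-2,7-dien-1-one | C1=CC[C@@]2(C)[C@@H]3C(=O)C=C(C)[C@H]2[C@@H]3C1(C)C | intermediate
21 | 7-hydroperoxylongipina-2,8-dien-1-one (C7 epimers) | OOC1C=C[C@@]2(C)[C@@H]3C(=O)C=C(C)[C@H]2[C@@H]3C1(C)C | intermediate
22 | longipina-2,8-diene-1,7-dione | O=C1C=C[C@@]2(C)[C@@H]3C(=O)C=C(C)[C@H]2[C@@H]3C1(C)C | intermediate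
23 | 1-(triethylsilyloxy)-3-methylidenelongipina-1,8-dien-7-one | O=C1C=C[C@@]2(C)[C@@H]3C(O[Si](CC)(CC)CC)=CC(=C)[C@H]2[C@@H]3C1(C)C | intermediate
24 | 7β-hydroxy-1-(triethylsilyloxy)-3-methylidenelongipina-1,8-diene | O[C@@H]1C=C[C@@]2(C)[C@@H]3C(O[Si](CC)(CC)CC)=CC(=C)[C@H]2[C@@H]3C1(C)C | intermediate
25 | 7β-hydroxylongipina-2,8-dien-1-one | O[C@@H]1C=C[C@@]2(C)[C@@H]3C(=O)C=C(C)[C@H]2[C@@H]3C1(C)C | intermediate
26 | angelic acid, (Z)-2-methylbut-2-enoic acid | C/C=C(/C)C(=O)O | starting material
27 | angelic 2,4,6-trichlorobenzoic anhydride | C/C=C(/C)C(=O)OC(=O)c1c(Cl)cc(Cl)cc1Cl | intermediate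
28 | 7β-angeloyloxylongipina-2,8-dien-1-one | C/C=C(/C)C(=O)O[C@@H]1C=C[C@@]2(C)[C@@H]3C(=O)C=C(C)[C@H]2[C@@H]3C1(C)C | intermediate
29 | 7β-angeloyloxy-8α,9α-dihydroxylongipin-2-en-1-one | C/C=C(/C)C(=O)O[C@@H]1[C@@H](O)[C@@H](O)[C@@]2(C)[C@@H]3C(=O)C=C(C)[C@H]2[C@@H]3C1(C)C | intermediate
30 | (R)-2-methylbutanoic acid | CC[C@@H](C)C(=O)O | starting material
31 | 7β-angeloyloxy-8α-[(R)-2-methylbutanoyloxy]-9α-hydroxylongipin-2-en-1-one | C/C=C(/C)C(=O)O[C@@H]1[C@@H](OC(=O)[C@H](C)CC)[C@@H](O)[C@@]2(C)[C@@H]3C(=O)C=C(C)[C@H]2[C@@H]3C1(C)C | target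

**Step count and risks**

Total steps: 16. Longest linear sequence: 16 steps (from 1).

Step 9. The tertiary radical may be captured too slowly by the phosphonium salt, abstract the aldehyde hydrogen, or the ylide may be protonated before ring closure. The two bonds are then made one after the other with known reactions, setting out from 12 and returning at 19. Cobalt-hydride Markovnikov hydrobromination (Co(acac)2, t-BuOOH, Et3SiH, TsBr) should give the tertiary bromide F1. Keck allylation (allyltributylstannane, AIBN, benzene, 80 °C) should bring the allyl group in anti to the two side arms to give the allyl compound F2. TBAF gives the triol F3 and Dess–Martin oxidation the diketo aldehyde F4. Aldehyde-selective methylenation (CH2I2, Zn, Ti(Oi-Pr)4) gives the diene F5, and ring-closing metathesis with the second-generation Grubbs catalyst closes the seven-membered ring to 19.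

Step 10. The condensation may stall at the strained aldol stage, proceed through an uncatalysed racemic background reaction, or discriminate poorly between the two acetyl groups. The fallback sets out from 19 and returns at 20. A stoichiometric chiral base (C2-symmetric lithium bis(1-phenylethyl)amide, the enantiomer that gives F6 being chosen by trial, with TMSCl present, THF, −100 °C) desymmetrises 19 to the mono silyl enol ether F6. TiCl4 at −78 °C effects the intramolecular Mukaiyama aldol addition to the β-hydroxy ketone F7, and MsCl/Et3N followed by DBU dehydrates it to 20.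

Step 11. Singlet oxygen may react too slowly with the hindered cis-disubstituted alkene, or the hydroperoxide may decompose before dehydration. The fallback sets out from 20 and returns at 22. Dimethyldioxirane (acetone, 0 °C) epoxidises the C7=C8 bond, the enone being inert, to the epoxide F8. Diethylaluminium 2,2,6,6-tetramethylpiperidide (toluene, 0 °C) removes a C9 hydrogen, the only β-hydrogens, and opens the epoxide to the allylic alcohol F9, which MnO2 oxidises to 22.

Further compounds
F1 | step 9 | 1-bromo-1-methyl-2,4-bis[1-(triethylsilyloxy)ethyl]-3-[1-(tert-butyldiphenylsilyloxy)-2-methylpropan-2-yl]cyclobutane | CC1(Br)[C@H](C(C)O[Si](CC)(CC)CC)[C@@H](C(C)(C)CO[Si](c2ccccc2)(c2ccccc2)C(C)(C)C)[C@@H]1C(C)O[Si](CC)(CC)CC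
F2 | step 9 | 1-allyl-1-methyl analogue of F1 (allyl trans to the two silyloxyethyl arms) | C[C@]1(CC=C)[C@H](C(C)O[Si](CC)(CC)CC)[C@@H](C(C)(C)CO[Si](c2ccccc2)(c2ccccc2)C(C)(C)C)[C@@H]1C(C)O[Si](CC)(CC)CC
F3 | step 9 | 2-[3-allyl-2,4-bis(1-hydroxyethyl)-3-methylcyclobutyl]-2-methylpropan-1-ol | C[C@]1(CC=C)[C@H](C(C)O)[C@@H](C(C)(C)CO)[C@@H]1C(C)O
F4 | step 9 | 2-(2,4-diacetyl-3-allyl-3-methylcyclobutyl)-2-methylpropanal | C[C@]1(CC=C)[C@H](C(C)=O)[C@@H](C(C)(C)C=O)[C@@H]1C(C)=O
F5 | step 9 | 1,1'-[2-allyl-2-methyl-4-(2-methylbut-3-en-2-yl)cyclobutane-1,3-diyl]di(ethan-1-one) | C[C@]1(CC=C)[C@H](C(C)=O)[C@@H](C(C)(C)C=C)[C@@H]1C(C)=O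
F6 | step 10 | mono(trimethylsilyl enol ether) of 19 at the C11 acetyl group | CC1(C)C=CC[C@@]2(C)[C@H](C(=C)O[Si](C)(C)C)[C@@H]1[C@@H]2C(C)=O
F7 | step 10 | 3-hydroxy-2,3-dihydrolongipin-7-en-1-one (aldol adduct, C3 epimers) | C1=CC[C@@]2(C)[C@@H]3C(=O)CC(C)(O)[C@H]2[C@@H]3C1(C)C
F8 | step 11 | 7,8-epoxylongipin-2-en-1-one (epoxide epimers) | O1C2C1C[C@@]1(C)[C@@H]3C(=O)C=C(C)[C@H]1[C@@H]3C2(C)C
F9 | step 11 | 7-hydroxylongipina-2,8-dien-1-one (C7 epimers) | OC1C=C[C@@]2(C)[C@@H]3C(=O)C=C(C)[C@H]2[C@@H]3C1(C)C
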